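**Retrosynthetic overview**
1. The last step forms the C–S bond: a thiolate displaces an allylic bromide on the 2‑(bromomethyl)cyclopentenone. The thiol, methyl (R)‑3‑mercaptolactate, comes from methyl (S)‑glycidate.
2. The 4‑hydroxy‑4‑acylcyclopent‑2‑enone ring is the last carbocycle formed. It arises by intramolecular aldol of a Z‑enedione, which comes from singlet‑oxygen opening of a 2‑acylfuran. This sets the C13 carbinol.
3. The 2‑acylfuran comes from opening the sclareolide lactone with a furyllithium. The tertiary 8‑OH released is dehydrated to the exocyclic C8(17) alkene.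
4. The decalin (rings A/B, C5, C9, C10) comes intact from (+)‑sclareolide. The 3β‑OH is installed by enzymatic C–H hydroxylation.

**Assumptions:** (i) a C3β‑selective P450BM3 variant (or Mucor plumbeus whole cells) hydroxylates sclareolide. (ii) (S)‑Methyl glycidate is commercial. (iii) The C13 aldol has only modest substrate control, so the epimers are separated.

---

**Step 1**
Reactants: 1 (+)‑sclareolide
Product: 2 3β‑hydroxysclareolide
Conditions: engineered P450BM3 (C3‑selective variant), E. coli whole cells, glucose, O2, KPi pH 8, 25 °C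
Reagents that add atoms: dioxygen, O=O (the O becomes the 3‑OH)
Why: Enzymatic C–H hydroxylation (oxygen rebound) at the equatorial C3–H β‑face gives the 3β‑alcohol. The ring‑fusion centres C5, C9 and C10 are untouched.

**Step 2**
Reactants: 2
Product: 3 3β‑OTES‑sclareolide
Conditions: TESOTf, 2,6‑lutidine, CH2Cl2, –78 → 0 °C
Reagents that add atoms: TESOTf, CC[Si](CC)(CC)OS(=O)(=O)C(F)(F)F (the TES group is retained)
Why: Silylation of the hindered secondary alcohol protects it from the later Burgess reagent and organolithium, and it can be removed with the other TES group. No stereocentre is created.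

**Step 3**
Reactants: 4 methyl 2‑methylfuran‑3‑carboxylate
Product: 5 (2‑methylfuran‑3‑yl)methanol
Conditions: LiAlH4, Et2O, 0 °C → rt
Reagents that add atoms: none
Why: Hydride reduction of the ester to the primary alcohol.

**Step 4**
Reactants: 5
Product: 6 triethyl[(2‑methylfuran‑3‑yl)methoxy]silane
Conditions: TESCl, imidazole, CH2Cl2, 0 °C → rt
Reagents that add atoms: TESCl, CC[Si](Cl)(CC)CC (the TES group is retained)
Why: Silylation protects the alcohol so that the furan C5–H can be lithiated selectively later.

**Step 5**
Reactants: 3 (TES‑sclareolide) and 6 (furan TES ether)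
Product: 7 ring‑opened hydroxy ketone: 8α‑OH, 3β‑OTES, C12 ketone bearing 5‑methyl‑4‑(TESOCH2)furan‑2‑yl
Conditions: (i) 6, n‑BuLi, THF, –78 → 0 °C; (ii) add 3, –78 → –40 °C; NH4Cl quench
Reagents that add atoms: none
Why: n‑BuLi deprotonates the free α‑position (C5) of 6. The furyllithium adds once to the lactone carbonyl, and the tetrahedral intermediate opens to the aryl ketone and the tertiary 8‑OH (organolithium addition to a lactone). No new stereocentre forms.

**Step 6**
Reactants: 7
Product: 8 Δ8(17) exocyclic alkene furyl ketone
Conditions: Burgess reagent, benzene, 50 °C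
Reagents that add atoms: none
Why: Burgess dehydration is a syn‑Ei elimination of the tertiary alcohol that favors loss of a methyl hydrogen (Hofmann‑type), giving the exocyclic methylene. C8 becomes sp2. The endocyclic Δ7 and Δ8 isomers are removed on AgNO3–silica.

**Step 7**
Reactants: 8
Product: 9 Z‑enedione (CH3C(=O)–C(CH2OTES)=CH–C(=O)–C(=O)–CH2‑decalin)
Conditions: O2, methylene blue, hν (visible), CH2Cl2, –78 °C; then Me2S, –78 °C → rt
Reagents that add atoms: O2, O=O (Me2S only removes oxygen and is not retained)
Why: Singlet‑oxygen [4+2] cycloaddition to the trisubstituted furan, then Me2S reduction of the endoperoxide, gives the cis‑enedione. The 1,1‑disubstituted alkene reacts far more slowly with 1O2. No stereocentre is formed.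

**Step 8**
Reactants: 9
Product: 10 cyclopentenone with the C13 tertiary alcohol, bis‑TES (13‑epimer mixture, desired C13 epimer isolated)
Conditions: DBU (0.2 equiv), CH2Cl2, –20 → 0 °C; separate C13 epimers by HPLC
Reagents that add atoms: none
Why: Intramolecular aldol (5‑enolendo‑exo‑trig). The methyl‑ketone enolate adds to the very electrophilic C13 ketone of the 1,2‑dione, and the retained C14=C15 enone gives the 4‑hydroxy‑4‑acylcyclopent‑2‑enone. C13 is set with only modest substrate control from the decalin, so the epimers are separated.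

**Step 9**
Reactants: 10
Product: 11 triol (3β‑OH, C13‑OH, CH2OH)
Conditions: HF·pyridine, pyridine/THF, 0 °C → rt
Reagents that add atoms: none (fluorine is not retained)
Why: Fluoride‑driven removal of both triethylsilyl ethers (silyl ether cleavage). All stereocentres are untouched and the tertiary α‑ketol has no epimerizable H.

**Step 10**
Reactants: 11
Product: 12 2‑(bromomethyl)cyclopentenone
Conditions: MsCl, Et3N, CH2Cl2, –20 °C; then LiBr, THF, 0 °C
Reagents that add atoms: LiBr, [Li+].[Br-] (MsCl is consumed as the transient mesylate and is not retained)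
Why: The unhindered primary allylic alcohol is mesylated selectively over the hindered 3‑OH and the tertiary C13‑OH. Finkelstein‑type SN2 by bromide then gives the allylic bromide with no stereochemical change.

**Step 11**
Reactants: 13 methyl (S)‑glycidate
Product: 14 methyl (R)‑3‑(acetylthio)‑2‑hydroxypropanoate
Conditions: AcSH, Et3N (cat.), CH2Cl2, 0 °C → rt
Reagents that add atoms: thioacetic acid, CC(=O)S
Why: Epoxide opening at the less hindered C3 leaves the C2–O bond untouched. The (S)‑epoxide gives the (R)‑hydroxy thioester because CIP priorities swap, not because the centre is inverted.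

**Step 12**
Reactants: 14
Product: 15 methyl (R)‑2‑hydroxy‑3‑mercaptopropanoate
Conditions: K2CO3, MeOH, 0 °C, 15 min, under Ar; AcOH quench
Reagents that add atoms: none (the acetyl group leaves as methyl acetate)
Why: Methanolysis of the thioacetate releases the thiol. The methyl ester is unchanged and the carbinol stereocentre is not involved.

**Step 13**
Reactants: 12 (allylic bromide) and 15 (thiol)
Product: 16 Alternarin A
Conditions: i‑Pr2NEt, CH2Cl2, –20 → 0 °C
Reagents that add atoms: none (the thiol is numbered reactant 15)
Why: The thiolate displaces the reactive allylic bromide by SN2 (any SN2′ adduct re‑ionizes) to give the conjugated thioether. No new stereocentre forms, and the mild base leaves C13 and the thioglycerate centre untouched.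

---

**Compound list**

1 | (+)‑sclareolide | C[C@@]12CC[C@H]3C(C)(C)CCC[C@]3(C)[C@H]1CC(=O)O2 | starting material
2 | 3β‑hydroxysclareolide | C[C@@]12CC[C@H]3C(C)(C)[C@@H](O)CC[C@]3(C)[C@H]1CC(=O)O2 | intermediate
3 | 3β‑OTES‑sclareolide | C[C@@]12CC[C@H]3C(C)(C)[C@@H](O[Si](CC)(CC)CC)CC[C@]3(C)[C@H]1CC(=O)O2 | intermediate
4 | methyl 2‑methylfuran‑3‑carboxylate | COC(=O)c1ccoc1C | starting material
5 | (2‑methylfuran‑3‑yl)methanol | Cc1occc1CO | intermediate
6 | triethyl[(2‑methylfuran‑3‑yl)methoxy]silane | CC[Si](CC)(CC)OCc1ccoc1C | intermediate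
7 | 8α‑hydroxy 3β‑OTES furyl ketone (ring‑opened) | C[C@@]1(O)CC[C@H]2C(C)(C)[C@@H](O[Si](CC)(CC)CC)CC[C@]2(C)[C@H]1CC(=O)c1cc(CO[Si](CC)(CC)CC)c(C)o1 | intermediate
8 | Δ8(17) furyl ketone | C=C1CC[C@H]2C(C)(C)[C@@H](O[Si](CC)(CC)CC)CC[C@]2(C)[C@H]1CC(=O)c1cc(CO[Si](CC)(CC)CC)c(C)o1 | intermediate
9 | Z‑enedione (1,2,4‑triketone) | C=C1CC[C@H]2C(C)(C)[C@@H](O[Si](CC)(CC)CC)CC[C@]2(C)[C@H]1CC(=O)C(=O)/C=C(/CO[Si](CC)(CC)CC)C(C)=O | intermediate
10 | 4‑hydroxy‑4‑acylcyclopentenone, bis‑TES | C=C1CC[C@H]2C(C)(C)[C@@H](O[Si](CC)(CC)CC)CC[C@]2(C)[C@H]1CC(=O)[C@]1(O)C=C(CO[Si](CC)(CC)CC)C(=O)C1 | intermediate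
11 | triol | C=C1CC[C@H]2C(C)(C)[C@@H](O)CC[C@]2(C)[C@H]1CC(=O)[C@]1(O)C=C(CO)C(=O)C1 | intermediate
12 | allylic bromide | C=C1CC[C@H]2C(C)(C)[C@@H](O)CC[C@]2(C)[C@H]1CC(=O)[C@]1(O)C=C(CBr)C(=O)C1 | intermediate
13 | methyl (S)‑glycidate | COC(=O)[C@@H]1CO1 | starting material
14 | methyl (R)‑3‑(acetylthio)‑2‑hydroxypropanoate | CC(=O)SC[C@H](O)C(=O)OC | intermediate
15 | methyl (R)‑2‑hydroxy‑3‑mercaptopropanoate | SC[C@H](O)C(=O)OC | intermediate
16 | Alternarin A | C=C1CC[C@H]2C(C)(C)[C@@H](O)CC[C@]2(C)[C@H]1CC(=O)[C@]1(O)C=C(CSC[C@H](O)C(=O)OC)C(=O)C1 | target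

---

**Total steps:** 13.
**Longest linear sequence:** 9 steps (Steps 1, 2, 5, 6, 7, 8, 9, 10, 13, from sclareolide).

**Three steps most likely to fail**
1. **Step 6 (dehydration).** The exocyclic and endocyclic alkene ratio is the risk. Fallback: convert the tertiary alcohol to its methyl xanthate (KHMDS, CS2, MeI) and carry out a Chugaev thermolysis. This is a different syn‑elimination mechanism with a strong Hofmann preference.
2. **Step 7 (photooxygenation).** The electron‑poor 2‑acylfuran may react slowly, and the exocyclic alkene may compete. Fallback: reduce the furyl ketone to the furylcarbinol (NaBH4), oxidize the more electron‑rich furan, carry out the aldol, and then oxidize C12‑OH with Dess–Martin periodinane. This changes the order of oxidation states.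
3. **Step 8 (aldol).** The risks are competing C11 enolization, which would give a six‑membered ring, and poor C13 diastereoselectivity. Fallback: switch from Brønsted‑base catalysis to enamine catalysis with a chiral primary amine (9‑amino‑9‑deoxy‑epi‑quinine·TFA). The enamine forms selectively at the methyl ketone, and the catalyst controls C13.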